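The depside ester is traced back to a diaryl ketone: the carbonyl carbon of ring A is bonded to C3 of ring B, and one oxygen atom is inserted between them at the very end. The key step, a Dakin oxidation, forms the C(=O)–O and O–C3 bonds in one operation and delivers the target directly. It exploits the free hydroxyls at C2 and C4 of ring B, which flank C3 and make ring B the migrating group. The precursor is 3-(2,4-dimethoxy-6-pentylbenzoyl)-2,4-dihydroxy-6-propylbenzoic acid; its carboxyl carbon is carried from the start as a formyl group, so the hydroxy-benzophenone never meets hot base.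

Key step: step 8

Remarks on the chemistry:
- Ring A is the 2,4-dimethoxy-6-pentylphenyl ring; ring B is numbered as the benzoic acid (C1 carboxyl, C2 and C4 oxygen, C3 the coupling carbon, C6 propyl). The target and precursor structures were checked against this numbering and need no correction.
- The target has no stereocentre; the carbinol, amino alkoxide and peroxy-adduct centres formed on the way are racemic and are all destroyed again.
- The ring B carboxyl carbon is installed as a formyl group in step 1 and oxidised before the phenols are freed. Carboxylating the finished 2-hydroxy-2'-methoxybenzophenone in hot base would invite xanthone formation by intramolecular displacement of methoxide.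

Step 1
Reactants: 1 5-propylresorcinol
Product: 3 2,4-dihydroxy-6-propylbenzaldehyde, via aryl iminium chloride 2 (not isolated)
Conditions: POCl3, DMF, MeCN, 0 °C → rt; then H2O, 50 °C
Reagents that add atoms: N,N-dimethylformamide, CN(C)C=O; water, O
Why: Vilsmeier–Haack formylation of the resorcinol should take place at the ring carbon para to one hydroxyl, ortho to the other and next to the propyl group, as it does for orcinol and olivetol, which places the future carboxyl carbon of ring B before any coupling.

Step 2
Reactants: 3 2,4-dihydroxy-6-propylbenzaldehyde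
Product: 4 2,4-bis(methoxymethoxy)-6-propylbenzaldehyde
Conditions: NaH, MOMCl, DMF, 0 °C → rt
Reagents that add atoms: chloromethyl methyl ether, COCCl
Why: Williamson etherification of the two sodium phenoxides with MOMCl should cap both phenols, the hydrogen-bonded one included, as methoxymethyl ethers that survive organolithium reagents and later direct lithiation to the carbon between them.

Step 3
Reactants: 5 1,3-dimethoxy-5-pentylbenzene
Product: 7 2,4-dimethoxy-6-pentylbenzaldehyde, via aryl iminium chloride 6 (not isolated)
Conditions: POCl3, DMF, 0 → 70 °C; then H2O, 50 °C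
Reagents that add atoms: N,N-dimethylformamide, CN(C)C=O; water, O
Why: Vilsmeier–Haack formylation of this resorcinol dimethyl ether should occur at the carbon that is ortho to one methoxy group, para to the other and next to the pentyl chain, the usual site for 5-alkyl-1,3-dimethoxybenzenes, and not at the more crowded carbon between the two methoxy groups.

Step 4
Reactants: 4 2,4-bis(methoxymethoxy)-6-propylbenzaldehyde; 7 2,4-dimethoxy-6-pentylbenzaldehyde
Product: 11 3-[(2,4-dimethoxy-6-pentylphenyl)(hydroxy)methyl]-2,4-bis(methoxymethoxy)-6-propylbenzaldehyde (racemic), via lithium amino alkoxide 8 (not isolated), via ring-lithiated amino alkoxide 9 (not isolated), via dilithium dialkoxide adduct 10 (not isolated)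
Conditions: lithium 4-methylpiperazin-1-ide (from 1-methylpiperazine, n-BuLi), THF, −20 °C; n-BuLi, TMEDA, −20 → 0 °C; 7, −78 → 0 °C; aq. NH4Cl
Reagents that add atoms: none
Why: Addition of the lithium amide masks the formyl group as an amino alkoxide that n-BuLi does not attack, directed ortho-metalation then removes the only ring proton flanked by two methoxymethoxy groups (C3 of ring B), and 1,2-addition of this aryllithium to aldehyde 7 should give the carbinol, whose new stereocentre is formed without control (racemic) and is erased in step 5, while aqueous work-up returns the formyl group.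

Step 5
Reactants: 11 3-[(2,4-dimethoxy-6-pentylphenyl)(hydroxy)methyl]-2,4-bis(methoxymethoxy)-6-propylbenzaldehyde
Product: 12 3-(2,4-dimethoxy-6-pentylbenzoyl)-2,4-bis(methoxymethoxy)-6-propylbenzaldehyde
Conditions: Dess–Martin periodinane, pyridine, CH2Cl2, 0 °C → rt
Reagents that add atoms: none
Why: Dess–Martin oxidation should turn the crowded diaryl carbinol into the diaryl ketone under mild buffered conditions that leave the formyl group, the methoxymethyl ethers and both electron-rich rings untouched.

Step 6
Reactants: 12 3-(2,4-dimethoxy-6-pentylbenzoyl)-2,4-bis(methoxymethoxy)-6-propylbenzaldehyde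
Product: 13 3-(2,4-dimethoxy-6-pentylbenzoyl)-2,4-bis(methoxymethoxy)-6-propylbenzoic acid
Conditions: NaClO2, NaH2PO4, 2-methyl-2-butene, t-BuOH/THF/H2O, 0 °C → rt
Reagents that add atoms: sodium chlorite, [Na+].[O-]Cl=O
Why: Pinnick oxidation should convert the formyl group into the carboxylic acid without affecting the diaryl ketone, and 2-methyl-2-butene traps the hypochlorous acid that could otherwise chlorinate the electron-rich rings.

Step 7
Reactants: 13 3-(2,4-dimethoxy-6-pentylbenzoyl)-2,4-bis(methoxymethoxy)-6-propylbenzoic acid
Product: 14 3-(2,4-dimethoxy-6-pentylbenzoyl)-2,4-dihydroxy-6-propylbenzoic acid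
Conditions: HCl (2 M), MeOH/THF, rt
Reagents that add atoms: none
Why: Acid-catalysed cleavage of the methoxymethyl ethers (acetal exchange with methanol) should be fast for both groups because each lies ortho to the ketone, so that room temperature suffices, the 2,4-dihydroxybenzoic acid is not decarboxylated and the doubly ortho-substituted carboxyl group escapes Fischer esterification.

Step 8
Reactants: 14 3-(2,4-dimethoxy-6-pentylbenzoyl)-2,4-dihydroxy-6-propylbenzoic acid
Product: 16 3-[(2,4-dimethoxy-6-pentylbenzoyl)oxy]-2,4-dihydroxy-6-propylbenzoic acid, via hydroperoxy adduct 15 (not isolated)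
Conditions: H2O2 (30% aq.), NaHCO3, THF/H2O, 0 °C → rt; then 1 M HCl to pH 2
Reagents that add atoms: hydrogen peroxide, OO
Why: The hydroperoxide anion adds to the ketone carbon that links ring A to C3 of ring B and gives adduct 15, in which C3 shifts from carbon to the proximal peroxide oxygen while hydroxide leaves, so the C(=O)–O and O–C3 bonds of the depside ester form in one operation. This is a Dakin oxidation, the base-mediated Baeyer–Villiger reaction of ortho-hydroxyaryl ketones, which is known for ortho-hydroxybenzophenones. No ring is closed and no stereocentre remains, since the tetrahedral carbon of 15 is transient. The step needs ring B to migrate in preference to ring A, and the ionised hydroxyls at C2 and C4, both ortho to the migrating carbon, donate far more strongly than the methoxy groups of ring A, so the oxygen should arrive exactly between the two hydroxyls. The new ester carbonyl is flanked by a methoxy group and the pentyl chain, which should shield it from perhydrolysis and from acyl transfer to the neighbouring phenoxides at this mild pH, and working at or below room temperature avoids base-induced xanthone closure of the 2-hydroxy-2'-methoxybenzophenone.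

Compound list
1 | 5-propylresorcinol (5-propylbenzene-1,3-diol) | CCCc1cc(O)cc(O)c1 | starting material
2 | [(2,4-dihydroxy-6-propylphenyl)methylidene]dimethyliminium chloride | CCCc1cc(O)cc(O)c1C=[N+](C)C.[Cl-] | intermediate
3 | 2,4-dihydroxy-6-propylbenzaldehyde | CCCc1cc(O)cc(O)c1C=O | intermediate
4 | 2,4-bis(methoxymethoxy)-6-propylbenzaldehyde | CCCc1cc(OCOC)cc(OCOC)c1C=O | intermediate
5 | 1,3-dimethoxy-5-pentylbenzene | CCCCCc1cc(OC)cc(OC)c1 | starting material
6 | [(2,4-dimethoxy-6-pentylphenyl)methylidene]dimethyliminium chloride | CCCCCc1cc(OC)cc(OC)c1C=[N+](C)C.[Cl-] | intermediate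
7 | 2,4-dimethoxy-6-pentylbenzaldehyde | CCCCCc1cc(OC)cc(OC)c1C=O | intermediate
8 | lithium [2,4-bis(methoxymethoxy)-6-propylphenyl](4-methylpiperazin-1-yl)methanolate (racemic) | CCCc1cc(OCOC)cc(OCOC)c1C(O[Li])N1CCN(C)CC1 | intermediate
9 | lithium [3-lithio-2,4-bis(methoxymethoxy)-6-propylphenyl](4-methylpiperazin-1-yl)methanolate (racemic) | CCCc1cc(OCOC)c([Li])c(OCOC)c1C(O[Li])N1CCN(C)CC1 | intermediate
10 | dilithium dialkoxide from addition of 9 to 7 (mixture of diastereomers) | CCCCCc1cc(OC)cc(OC)c1C(O[Li])c1c(OCOC)cc(CCC)c(C(O[Li])N2CCN(C)CC2)c1OCOC | intermediate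
11 | 3-[(2,4-dimethoxy-6-pentylphenyl)(hydroxy)methyl]-2,4-bis(methoxymethoxy)-6-propylbenzaldehyde (racemic) | CCCCCc1cc(OC)cc(OC)c1C(O)c1c(OCOC)cc(CCC)c(C=O)c1OCOC | intermediate
12 | 3-(2,4-dimethoxy-6-pentylbenzoyl)-2,4-bis(methoxymethoxy)-6-propylbenzaldehyde | CCCCCc1cc(OC)cc(OC)c1C(=O)c1c(OCOC)cc(CCC)c(C=O)c1OCOC | intermediate
13 | 3-(2,4-dimethoxy-6-pentylbenzoyl)-2,4-bis(methoxymethoxy)-6-propylbenzoic acid | CCCCCc1cc(OC)cc(OC)c1C(=O)c1c(OCOC)cc(CCC)c(C(=O)O)c1OCOC | intermediate
14 | 3-(2,4-dimethoxy-6-pentylbenzoyl)-2,4-dihydroxy-6-propylbenzoic acid | CCCCCc1cc(OC)cc(OC)c1C(=O)c1c(O)cc(CCC)c(C(=O)O)c1O | intermediate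
15 | 3-[(2,4-dimethoxy-6-pentylphenyl)(hydroperoxy)(hydroxy)methyl]-2,4-dihydroxy-6-propylbenzoic acid (racemic, transient) | CCCCCc1cc(OC)cc(OC)c1C(O)(OO)c1c(O)cc(CCC)c(C(=O)O)c1O | intermediate
16 | 3-[(2,4-dimethoxy-6-pentylbenzoyl)oxy]-2,4-dihydroxy-6-propylbenzoic acid | CCCCCc1cc(OC)cc(OC)c1C(=O)Oc1c(O)cc(CCC)c(C(=O)O)c1O | target

Total step count: 8 steps.
Longest linear sequence: 7 steps (steps 1, 2, 4, 5, 6, 7, 8); step 3 is a one-step branch.

Steps most likely to fail

Step 8. The hydroperoxide anion may fail to add to a carbonyl group that is shielded by four ortho substituents and deactivated by the flanking phenoxides. Ring A may also migrate in competition, or the new ester may undergo acyl transfer or perhydrolysis. The fallback makes the C3–O bond and the ester separately by known chemistry; it sets out from 4 and 7 and comes back to the route at 16. Aldehyde 4 is converted as in step 4 into 9, which is trapped with B(OMe)3 and hydrolysed to [3-formyl-2,6-bis(methoxymethoxy)-4-propylphenyl]boronic acid F1. NaBO3 in aqueous THF then oxidises the C–B bond to give 3-hydroxy-2,4-bis(methoxymethoxy)-6-propylbenzaldehyde F2. Aldehyde 7 is oxidised with NaClO2 to 2,4-dimethoxy-6-pentylbenzoic acid F3 and converted with oxalyl chloride into 2,4-dimethoxy-6-pentylbenzoyl chloride F4. Acylation of the sodium phenoxide of F2 (NaH, THF) with F4 should give 3-formyl-2,6-bis(methoxymethoxy)-4-propylphenyl 2,4-dimethoxy-6-pentylbenzoate F5. NaClO2 oxidation of its formyl group gives 3-[(2,4-dimethoxy-6-pentylbenzoyl)oxy]-2,4-bis(methoxymethoxy)-6-propylbenzoic acid F6, and HCl in methanol at room temperature removes both methoxymethyl groups to give 16.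

Step 4. Masking of the hindered formyl group may be incomplete, so that n-BuLi adds to it, and surplus n-BuLi may consume aldehyde 7 before the crowded aryllithium does. The fallback replaces the masked aldehyde by an alcohol that protects itself on deprotonation; it sets out from 4 and comes back to the route at 12. NaBH4 in methanol reduces 4 to [2,4-bis(methoxymethoxy)-6-propylphenyl]methanol F7. n-BuLi (2.2 equiv) in THF at 0 °C forms the alkoxide and lithiates C3 to give lithium [3-lithio-2,4-bis(methoxymethoxy)-6-propylphenyl]methanolate F8. This adds to 7 to give (2,4-dimethoxy-6-pentylphenyl)[3-(hydroxymethyl)-2,6-bis(methoxymethoxy)-4-propylphenyl]methanol F9, and excess Dess–Martin periodinane oxidises both alcohols to 12.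

Step 7. The liberated 2,4-dihydroxybenzoic acid may lose CO2 under the acidic conditions, or cleavage of the ethers may stall. The fallback reverses the order of deprotection and oxidation so that the carboxylic acid never meets mineral acid; it sets out from 12 and comes back to the route at 14. The methoxymethyl groups of 12 are removed first (HCl, MeOH/THF, rt) to give 3-(2,4-dimethoxy-6-pentylbenzoyl)-2,4-dihydroxy-6-propylbenzaldehyde F10. Its formyl group is then oxidised with NaClO2 and NaH2PO4 in the presence of sulfamic acid and 2-methyl-2-butene to give 14.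

Further compounds
F1 | step 8 | [3-formyl-2,6-bis(methoxymethoxy)-4-propylphenyl]boronic acid | CCCc1cc(OCOC)c(B(O)O)c(OCOC)c1C=O
F2 | step 8 | 3-hydroxy-2,4-bis(methoxymethoxy)-6-propylbenzaldehyde | CCCc1cc(OCOC)c(O)c(OCOC)c1C=O
F3 | step 8 | 2,4-dimethoxy-6-pentylbenzoic acid | CCCCCc1cc(OC)cc(OC)c1C(=O)O
F4 | step 8 | 2,4-dimethoxy-6-pentylbenzoyl chloride | CCCCCc1cc(OC)cc(OC)c1C(=O)Cl
F5 | step 8 | 3-formyl-2,6-bis(methoxymethoxy)-4-propylphenyl 2,4-dimethoxy-6-pentylbenzoate | CCCCCc1cc(OC)cc(OC)c1C(=O)Oc1c(OCOC)cc(CCC)c(C=O)c1OCOC
F6 | step 8 | 3-[(2,4-dimethoxy-6-pentylbenzoyl)oxy]-2,4-bis(methoxymethoxy)-6-propylbenzoic acid | CCCCCc1cc(OC)cc(OC)c1C(=O)Oc1c(OCOC)cc(CCC)c(C(=O)O)c1OCOC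
F7 | step 4 | [2,4-bis(methoxymethoxy)-6-propylphenyl]methanol | CCCc1cc(OCOC)cc(OCOC)c1CO
F8 | step 4 | lithium [3-lithio-2,4-bis(methoxymethoxy)-6-propylphenyl]methanolate | CCCc1cc(OCOC)c([Li])c(OCOC)c1CO[Li]
F9 | step 4 | (2,4-dimethoxy-6-pentylphenyl)[3-(hydroxymethyl)-2,6-bis(methoxymethoxy)-4-propylphenyl]methanol (racemic) | CCCCCc1cc(OC)cc(OC)c1C(O)c1c(OCOC)cc(CCC)c(CO)c1OCOC
F10 | step 7 | 3-(2,4-dimethoxy-6-pentylbenzoyl)-2,4-dihydroxy-6-propylbenzaldehyde | CCCCCc1cc(OC)cc(OC)c1C(=O)c1c(O)cc(CCC)c(C=O)c1O
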